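**Retrosynthetic overview**
- Target 15 comes from 3-nonadecylphenol 14 by para-oxidation, so the C1 carbonyl oxygen is introduced last. Phenol 14 comes from methyl 6-nonadecylsalicylate 12 by ester cleavage and loss of CO2.
- Salicylate 12 comes from cyclohexenone ester 10 by dehydrogenation. Ester 10 comes from open-chain methyl 3,7-dioxohexacosanoate 8 by an intramolecular Knoevenagel–aldol condensation (chain C2 onto chain C7), the only ring-forming event of the route.
- Diketo ester 8 comes from 5-oxotetracosanoic acid 4 and a malonate half ester by decarboxylative Claisen extension. Acid 4 comes from the nonadecyl Grignard reagent and glutaric anhydride.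
- Feature the strategy rests on: the single six-membered carbocycle of the quinone. Its C2–C3 bond (C2 carrying the nonadecyl chain, C3 the ring CH next to the C4 carbonyl) is the aldol bond. C4=O is the chain's C3 ketone, C5, C6 and C1 are chain C4 to C6, and C1 stays unoxidised until the final step.

Key step: step 3

Assumption: the target has no stereocentre, so no stereocontrol is needed; 1-bromononadecane is taken as a catalogue compound.

**Route**

Step 1
Reactants: 1 1-bromononadecane; 2 glutaric anhydride
Product: 4 5-oxotetracosanoic acid, via nonadecylmagnesium bromide 3 (not isolated)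
Conditions: Mg, I2 (cat.), THF, 50 °C; then added slowly to 2 (1.5 equiv), THF, −40 °C to rt; aq. HCl
Reagents that add atoms: none
Why: Grignard formation followed by nucleophilic ring opening of the cyclic anhydride, in which inverse addition to excess anhydride at low temperature should stop the reaction at the magnesium keto-carboxylate, whose ketone is less electrophilic than the remaining anhydride.

Step 2
Reactants: 4 5-oxotetracosanoic acid; 5 potassium monomethyl malonate (KO2CCH2CO2Me)
Product: 8 methyl 3,7-dioxohexacosanoate, via 1-(1H-imidazol-1-yl)tetracosane-1,5-dione 6 (not isolated), via chloromagnesium methyl malonate 7 (not isolated)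
Conditions: CDI, THF, rt; then 5, MgCl2, Et3N, MeCN, rt to 40 °C; aq. HCl
Reagents that add atoms: none
Why: Masamune–Brooks decarboxylative Claisen extension, in which the acyl imidazolide C-acylates the magnesium-chelated malonate half ester with loss of CO2 under near-neutral conditions that should leave the remote C5 ketone untouched.

Step 3
Reactants: 8 methyl 3,7-dioxohexacosanoate
Product: 10 methyl 2-nonadecyl-6-oxocyclohex-1-ene-1-carboxylate, via methyl 2-hydroxy-2-nonadecyl-6-oxocyclohexane-1-carboxylate 9 (not isolated)
Conditions: piperidine (0.2 equiv), AcOH (0.4 equiv), toluene, reflux, Dean–Stark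
Reagents that add atoms: none
Why: Piperidinium acetate converts the β-keto ester terminus into its enol or enamino ester, whose C2 carbon adds to the C7 ketone to give the tertiary aldol 9, and azeotropic removal of water drives dehydration to the tetrasubstituted alkene conjugated with both carbonyl groups. The closest known reaction type is the intramolecular Knoevenagel condensation of a β-keto ester onto the ketone of a 1,5-dicarbonyl chain, the laboratory counterpart of the C2–C7 aldol folding of alkylsalicylate polyketide assembly. The only ring, the six-membered carbocycle, is closed by a 6-exo-trig aldol (6-enolexo through the ester enol, equally allowed as 6-enolendo through the ketone enol or the enamine). No stereocentre remains, because both centres of 9 are erased on dehydration. The step needs site selectivity among four enolisable positions: C2 is the only doubly activated methylene and far more acidic than C4, C6 or C8, closures of C4 onto C7 or C6 onto C3 would give four-membered rings, and the competing six-membered closure of C8 onto C3 should be suppressed because C3 is held as the enol or vinylogous carbamate of the β-keto ester under these mild conditions.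

Step 4
Reactants: 10 methyl 2-nonadecyl-6-oxocyclohex-1-ene-1-carboxylate
Product: 12 methyl 2-hydroxy-6-nonadecylbenzoate, via methyl 5-bromo-2-nonadecyl-6-oxocyclohex-1-ene-1-carboxylate 11 (not isolated)
Conditions: CuBr2 (2.1 equiv), LiBr (1 equiv), MeCN, reflux
Reagents that add atoms: none
Why: Oxidative aromatisation of a 2-alkoxycarbonylcyclohexenone by CuBr2-mediated α-bromination of the ketone at C5 and loss of HBr, the resulting cyclohexadienone tautomerising to the hydrogen-bonded salicylate, whose ester-deactivated ring should resist further bromination at this stoichiometry.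

Step 5
Reactants: 12 methyl 2-hydroxy-6-nonadecylbenzoate
Product: 13 2-hydroxy-6-nonadecylbenzoic acid
Conditions: KOH, DMSO/H2O, 110 °C; then aq. HCl, 0 °C
Reagents that add atoms: potassium hydroxide, [K+].[OH-]
Why: Saponification of a hindered 2,6-disubstituted benzoate, for which poorly solvated hydroxide in aqueous DMSO should overcome the slow attack at the flanked ester carbonyl, with cold acidification freeing the acid below the temperature at which it loses CO2.

Step 6
Reactants: 13 2-hydroxy-6-nonadecylbenzoic acid
Product: 14 3-nonadecylphenol
Conditions: neat, 200 °C, N2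
Reagents that add atoms: none
Why: Thermal protodecarboxylation of an ortho-hydroxybenzoic acid through its keto tautomer (the anacardic acid to cardanol conversion), which needs no reagent and should leave the phenol and the saturated chain unchanged.

Step 7
Reactants: 14 3-nonadecylphenol
Product: 15 2-nonadecyl-1,4-benzoquinone (2-nonadecylcyclohexa-2,5-diene-1,4-dione)
Conditions: ON(SO3K)2 (2.5 equiv), KH2PO4, methyltrioctylammonium chloride (cat.), CH2Cl2/H2O, rt
Reagents that add atoms: potassium nitrosodisulfonate ON(SO3K)2, [K+].[K+].[O]N(S(=O)(=O)[O-])S(=O)(=O)[O-]
Why: Teuber oxidation, in which two equivalents of the nitrosodisulfonate radical should convert a phenol with a free para position into the para-benzoquinone, the new oxygen entering at C4 of the phenol next to the chain (C1 of the target), with phase transfer carrying the oxidant to the lipophilic substrate.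

**Compound list**

1 | 1-bromononadecane | CCCCCCCCCCCCCCCCCCCBr | starting material
2 | glutaric anhydride | O=C1CCCC(=O)O1 | starting material
3 | nonadecylmagnesium bromide | CCCCCCCCCCCCCCCCCCC[Mg]Br | intermediate (not isolated)
4 | 5-oxotetracosanoic acid | CCCCCCCCCCCCCCCCCCCC(=O)CCCC(=O)O | intermediate
5 | potassium monomethyl malonate | COC(=O)CC(=O)[O-].[K+] | starting material
6 | 1-(1H-imidazol-1-yl)tetracosane-1,5-dione (acyl imidazolide of 4) | CCCCCCCCCCCCCCCCCCCC(=O)CCCC(=O)n1ccnc1 | intermediate (not isolated)
7 | chloromagnesium methyl malonate, ClMgO2CCH2CO2Me | COC(=O)CC(=O)[O-].[Mg+2].[Cl-] | intermediate (not isolated)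
8 | methyl 3,7-dioxohexacosanoate | CCCCCCCCCCCCCCCCCCCC(=O)CCCC(=O)CC(=O)OC | intermediate
9 | methyl 2-hydroxy-2-nonadecyl-6-oxocyclohexane-1-carboxylate (racemic, mixture of diastereomers) | CCCCCCCCCCCCCCCCCCCC1(O)CCCC(=O)C1C(=O)OC | intermediate (not isolated)
10 | methyl 2-nonadecyl-6-oxocyclohex-1-ene-1-carboxylate | CCCCCCCCCCCCCCCCCCCC1=C(C(=O)OC)C(=O)CCC1 | intermediate
11 | methyl 5-bromo-2-nonadecyl-6-oxocyclohex-1-ene-1-carboxylate (racemic) | CCCCCCCCCCCCCCCCCCCC1=C(C(=O)OC)C(=O)C(Br)CC1 | intermediate (not isolated)
12 | methyl 2-hydroxy-6-nonadecylbenzoate | CCCCCCCCCCCCCCCCCCCc1cccc(O)c1C(=O)OC | intermediate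
13 | 2-hydroxy-6-nonadecylbenzoic acid | CCCCCCCCCCCCCCCCCCCc1cccc(O)c1C(=O)O | intermediate
14 | 3-nonadecylphenol | CCCCCCCCCCCCCCCCCCCc1cccc(O)c1 | intermediate
15 | 2-nonadecyl-1,4-benzoquinone | CCCCCCCCCCCCCCCCCCCC1=CC(=O)C=CC1=O | target

**Step count**

Total steps: 7. Longest linear sequence: 7 steps (1 to 15).

**Steps most likely to fail**

1. Step 3 (key cyclisation). The risks are closure of the chain-side C8 onto C3 in place of C2 onto C7, stalling at the aldol stage, and aminolysis or retro-Claisen cleavage of the β-keto ester on prolonged heating. Fallback: build the ring by Michael–aldol annulation of an acetoacetate with an enal. Setting out from 1, the Grignard reagent 3 would be formylated with DMF to give icosanal F1. Wittig homologation with Ph3P=CHCHO (toluene, 80 °C) should give (E)-docos-2-enal F2. NaOMe-catalysed conjugate addition of methyl acetoacetate in MeOH, then aldol condensation completed with TsOH in refluxing toluene, should give methyl 6-nonadecyl-2-oxocyclohex-3-ene-1-carboxylate F3. Aromatisation of F3 with CuBr2/LiBr in MeCN rejoins the route at salicylate 12.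

2. Step 7 (para-oxidation). The risks are incomplete oxidation because the waxy phenol and the water-soluble radical stay in separate phases, and over-oxidation or coupling of the phenoxyl radical. Fallback: install the para oxygen by way of nitrogen. Setting out from 14, nitrosation (NaNO2, AcOH/EtOH, 0 °C) para to the hydroxyl should give 4-nitroso-3-nonadecylphenol F4. Reduction with Na2S2O4 in aqueous NaOH/EtOH should give 4-amino-3-nonadecylphenol F5. Oxidation with FeCl3 in aqueous HCl/THF, with hydrolysis of the quinone imine, comes back to the route at target 15.

3. Step 4 (aromatisation). The risks are bromination at the allylic first carbon of the side chain in place of the ring α-carbon, and further bromination of the phenol once formed. Fallback: remove the ester before aromatising. Setting out from 10, acidic hydrolysis and decarboxylation (aq. HCl, AcOH, reflux) should give 3-nonadecylcyclohex-2-en-1-one F6. Aerobic dehydrogenation (Pd(OCOCF3)2, 2-(dimethylamino)pyridine, TsOH, O2, DMSO, 80 °C) would then give 3-nonadecylphenol, rejoining the route at 14 and bypassing 12 and 13.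

**Further compounds**

F1 | step 3 | icosanal | CCCCCCCCCCCCCCCCCCCC=O
F2 | step 3 | (E)-docos-2-enal | CCCCCCCCCCCCCCCCCCC/C=C/C=O
F3 | step 3 | methyl 6-nonadecyl-2-oxocyclohex-3-ene-1-carboxylate (racemic, mixture of diastereomers) | CCCCCCCCCCCCCCCCCCCC1CC=CC(=O)C1C(=O)OC
F4 | step 7 | 4-nitroso-3-nonadecylphenol | CCCCCCCCCCCCCCCCCCCc1cc(O)ccc1N=O
F5 | step 7 | 4-amino-3-nonadecylphenol | CCCCCCCCCCCCCCCCCCCc1cc(O)ccc1N
F6 | step 4 | 3-nonadecylcyclohex-2-en-1-one | CCCCCCCCCCCCCCCCCCCC1=CC(=O)CCC1
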